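The runs come from a simulation with made-up constants, and the scatter is random.

The ratio of product to electrophile missing from the balance shows how the nucleophile competes with a side loss, presumably to the protic impurity, whose charge is half that of the electrophile.

all flasks: electrophile 0.052 M

| run | nucleophile | free base | protic impurity | remark | time |
|---|---|---|---|---|---|
| ochre | 2 equiv | 0.15 equiv | 0.026 M | run made earlier |  |
| amber | 2 equiv | 0.60 equiv | 0.026 M | run made earlier |  |
| green | 1 equiv | 0.30 equiv | 0.026 M | run made earlier |  |
| flask | 2.00 equiv | 0.300 equiv | 0.0260 M |  | 1.0 h |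

| run | time / min | electrophile / % | product / % |
|---|---|---|---|
| ochre | 10.0 | 52.5 | 38.6 |
| ochre | 25.0 | 26.7 | 57.8 |
| ochre | 50.0 | 10.9 | 70.6 |
| ochre | 80.0 | 4.2 | 74.6 |
| amber | 20.0 | 30.2 | 55.1 |
| amber | 40.0 | 12.9 | 69.3 |
| amber | 50.0 | 10.0 | 72.7 |
| amber | 80.0 | 2.9 | 77.4 |
| green | 6.00 | 77.7 | 15.3 |
| green | 12.0 | 65.0 | 24.0 |
| green | 30.0 | 41.7 | 40.0 |
| green | 80.0 | 18.8 | 51.8 |

(each reading ± 0.5 percentage points)

- the analysis behind the earlier runs scatters by 0.5 percentage points, standard deviation
- the earlier runs do not show how much of nucleophile is bound; that part of a forecast is a guess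

1. part of the electrophile that has reacted at 1.0 h
2. share of the unused nucleophile that is free and not bound as protonated nucleophile, at 1.0 h

First instants: in the green run, at one equivalent, 15.3% product stands against 7.00% missing at 6.00 min. This gives the split ratio per equivalent of nucleophile, a selectivity factor, as a reading: 2.19. The ochre run, with 2 equiv, reads 4.34 at 10.0 min, twice the green value, so the split follows the nucleophile charge.

Middle: at 50.0 min the ochre run holds 10.9% electrophile and the amber run 10.0%, a gap of 0.9 percentage points against a scatter of 0.5 points, despite 0.15 equiv against 0.60 equiv of free base.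

End: between 50.0 min and 80.0 min, new product over newly missing electrophile in the ochre run reads 1.48, below the 4.37 that the split gives for 2.00 equiv. The free nucleophile has shrunk, but the readings do not show how much is bound.

My own reckoning interpolates the logarithm of the electrophile left to 1.0 h: 7.93% for ochre and 6.62% for amber. The geometric mean suits a base charge of 0.300 equiv, and it gives 92.8% reacted.

The forecast differs slightly: 92.4% (91% to 93.6%) reacted and 61% (46% to 76%) free, with the remark “Late rates suggest about 60%, but this is a guess”.

The flask gives 92.5% reacted and 58.2% of the unused nucleophile free, with 73.5% product beside 19.0% quenched substrate.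

    acid set free → by-product carried off (k = 1.12 × 10⁻⁴ s⁻¹)
    acid set free + free base ⇌ salt of the base, settled at all times (K = 42000 M⁻¹)
    electrophile + protic impurity → quenched substrate (k = 0.00855 M⁻¹ s⁻¹)
    nucleophile + acid set free ⇌ protonated nucleophile, settled at all times (K = 14000 M⁻¹)
    electrophile + nucleophile → acid set free + product (k = 0.0104 M⁻¹ s⁻¹)

That whole-run split in the flask, 3.88, lies below 4.37, so the mean over the curve sits 11.2% under the value scaled from the charge. With 0.500 equiv of nucleophile, the split predicts 1.09. That neighbour flask computes to 29.8% product against 30.7% quenched substrate, a split of 0.971, with 60.5% reacted.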